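**Retrosynthetic overview**
- Feature: in pyran ring B the vinylic carbon C4 is bonded to C4a, the ring A carbon next to oxygen-bearing C8a, and O1 ends at the gem-dimethyl carbon C2. C4 is therefore the formyl carbon of a salicylaldehyde, and C3–C2(CH3)2 is an isobutenyl nucleophile.
- Ring B is the only ring built (ring A and the anisyl ring are bought). It is cut at C3–C4 and O1–C2: borono-Mannich alkenylation, expulsion of the amine to an ortho-quinone methide, then oxa-6π closure.
- The salicylaldehyde has the future O1 as its only free OH and the future C5 oxygen as a MOM ether. It is traced to isovanillin by exchange of CHO for O (Baeyer–Villiger) and formylation of the carbon between two ether oxygens.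
- After ring B, the C5 OMOM group directs lithiation to C6. The C6–C(=O) bond is made with the Weinreb amide of 4-methoxyphenylacetic acid, the CH2 is oxidised to the second carbonyl, and the MOM group is removed last.

Key step: step 6

Assumption: the target is achiral and is treated as the open, hydrogen-bonded 2-hydroxybenzil form drawn, so no stereocentre has to be set.

**Step 1**
Reactants: 1 isovanillin (3-hydroxy-4-methoxybenzaldehyde)
Product: 2 3-(benzyloxy)-4-methoxybenzaldehyde
Conditions: BnBr, K2CO3, DMF, rt
Reagents that add atoms: benzyl bromide, BrCc1ccccc1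
Why: Williamson ether synthesis, in which the phenoxide of 1 displaces bromide from the benzylic halide while the aldehyde is inert to carbonate.

**Step 2**
Reactants: 2 3-(benzyloxy)-4-methoxybenzaldehyde
Product: 4 3-(benzyloxy)-4-methoxyphenol, via aryl formate 3 (not isolated)
Conditions: mCPBA, CH2Cl2, 0 °C → rt; aq. NaHCO3 wash; crude 3, K2CO3 (cat.), MeOH, rt
Reagents that add atoms: mCPBA, O=C(OO)c1cccc(Cl)c1
Why: Baeyer–Villiger oxidation, in which the electron-rich aryl group (para methoxy) migrates in preference to hydrogen, followed by base-catalysed methanolysis of the formate, which leaves the benzyl ether untouched.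

**Step 3**
Reactants: 4 3-(benzyloxy)-4-methoxyphenol
Product: 5 2-(benzyloxy)-1-methoxy-4-(methoxymethoxy)benzene
Conditions: MOMCl, i-Pr2NEt, CH2Cl2, 0 °C → rt
Reagents that add atoms: chloromethyl methyl ether, COCCl
Why: O-alkylation of the phenol by the reactive α-chloro ether (acetal protection) installs the coordinating group that serves both later lithiations and is orthogonal to the benzyl ether.

**Step 4**
Reactants: 5 2-(benzyloxy)-1-methoxy-4-(methoxymethoxy)benzene
Product: 8 2-(benzyloxy)-3-methoxy-6-(methoxymethoxy)benzaldehyde, via aryllithium 6 (not isolated), via lithium hemiaminal alkoxide 7 (not isolated)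
Conditions: n-BuLi, THF, −20 → 0 °C; DMF, −78 °C → rt; H2O
Reagents that add atoms: DMF, CN(C)C=O; n-butyllithium, [Li]CCCC (lithium held only in 6 and 7)
Why: Directed ortho-metalation with DMF formylation, in which the C–H between OMOM and OBn is acidified and coordinated from both sides (the site at which 1,2,4-trialkoxybenzenes are known to lithiate), so it should be removed faster than the other ring hydrogens or the benzylic ones at or below 0 °C.

**Step 5**
Reactants: 8 2-(benzyloxy)-3-methoxy-6-(methoxymethoxy)benzaldehyde
Product: 9 2-hydroxy-3-methoxy-6-(methoxymethoxy)benzaldehyde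
Conditions: H2 (1 atm), 10% Pd/C, EtOAc, rt
Reagents that add atoms: none
Why: Catalytic hydrogenolysis of the benzylic C–O bond, which in ethyl acetate at one atmosphere is much faster than reduction of the flanked, electron-rich aldehyde and does not affect the MOM acetal.

**Step 6**
Reactants: 9 2-hydroxy-3-methoxy-6-(methoxymethoxy)benzaldehyde; 10 (2-methylprop-1-en-1-yl)boronic acid
Product: 13 8-methoxy-5-(methoxymethoxy)-2,2-dimethyl-2H-chromene, via allylic dibenzylamine 11 (not isolated), via ortho-quinone methide 12 (not isolated)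
Conditions: Bn2NH (1 equiv), 10 (1.5 equiv), 1,4-dioxane, rt, then 90 °C
Reagents that add atoms: dibenzylamine, C(NCc1ccccc1)c1ccccc1 (its atoms are held only in 11 and leave again)
Why: Dibenzylamine condenses with the aldehyde of 9 to an iminium ion, the neighbouring phenoxide binds the boron of 10, and the isobutenyl group moves within this tetracoordinate boronate from boron to the iminium carbon (C3–C4 bond) to give racemic 11. On heating, the phenol helps to expel dibenzylamine from the benzylic and allylic carbon, and the O=C8a–C4a=C4–C3=C2 array of the resulting 12 closes ring B by a thermal, disrotatory oxa-6π electrocyclisation (O1–C2 bond) driven by rearomatisation of ring A. The closest known reaction type is the amine-mediated Petasis borono-Mannich condensation of salicylaldehydes with alkenylboronic acids that runs on to 2H-chromenes, applied here to a 6-alkoxy salicylaldehyde and a β,β-dimethyl alkenylboronic acid. No stereocentre survives, since the nitrogen-bearing carbon of 11 becomes sp2 C4 and C2 carries two identical methyl groups. The selectivity needed is the choice of the oxygen that becomes O1, and it is secured because only the hydroxyl next to the methoxy group is free to bind boron, push out the amine and close the ring, while the other ortho oxygen is locked as its MOM ether. That MOM group should also press the alkenyl chain of 12 towards the carbonyl side (Z geometry, as closure requires), and the three donor oxygens ease the ionisation, which offsets slower iminium formation at the flanked aldehyde.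

**Step 7**
Reactants: 14 4-methoxyphenylacetic acid
Product: 16 N-methoxy-N-methyl-2-(4-methoxyphenyl)acetamide, via acyl imidazole 15 (not isolated)
Conditions: CDI, CH2Cl2, rt; then MeNH(OMe)·HCl, rt
Reagents that add atoms: N,O-dimethylhydroxylamine hydrochloride, CNOC.Cl; 1,1'-carbonyldiimidazole, O=C(n1ccnc1)n1ccnc1 (its atoms are held only in 15)
Why: Amide formation through CDI activation, in which the acyl imidazole is aminolysed by the hydroxylamine set free from its salt by the imidazole already present.

**Step 8**
Reactants: 13 8-methoxy-5-(methoxymethoxy)-2,2-dimethyl-2H-chromene; 16 N-methoxy-N-methyl-2-(4-methoxyphenyl)acetamide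
Product: 19 1-[8-methoxy-5-(methoxymethoxy)-2,2-dimethyl-2H-chromen-6-yl]-2-(4-methoxyphenyl)ethan-1-one, via C6 aryllithium 17 (not isolated), via lithium chelate adduct 18 (not isolated)
Conditions: n-BuLi, TMEDA, THF, −20 → 0 °C; 16, THF, −78 → 0 °C; H2O
Reagents that add atoms: n-butyllithium, [Li]CCCC (lithium held only in 17 and 18)
Why: Directed ortho-metalation followed by Weinreb ketone synthesis, in which the bidentate MOM ether at C5 steers the base to C6 rather than to C7 beside the weaker methoxy director, and the chelated adduct persists until the quench so that no second addition takes place.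

**Step 9**
Reactants: 19 1-[8-methoxy-5-(methoxymethoxy)-2,2-dimethyl-2H-chromen-6-yl]-2-(4-methoxyphenyl)ethan-1-one
Product: 20 1-[8-methoxy-5-(methoxymethoxy)-2,2-dimethyl-2H-chromen-6-yl]-2-(4-methoxyphenyl)ethane-1,2-dione
Conditions: SeO2, 1,4-dioxane, 100 °C
Reagents that add atoms: selenium dioxide, O=[Se]=O
Why: Riley oxidation, in which SeO2 attacks the enol at the CH2 activated by both the carbonyl and the anisyl ring and collapses to the 1,2-diketone, while the chromene alkene has no allylic hydrogen (C2 is quaternary) and so offers no ene pathway.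

**Step 10**
Reactants: 20 1-[8-methoxy-5-(methoxymethoxy)-2,2-dimethyl-2H-chromen-6-yl]-2-(4-methoxyphenyl)ethane-1,2-dione
Product: 21 dielsianone, 1-(5-hydroxy-8-methoxy-2,2-dimethyl-2H-chromen-6-yl)-2-(4-methoxyphenyl)ethane-1,2-dione
Conditions: 3 M aq. HCl, THF, 50 °C
Reagents that add atoms: none
Why: Acid-catalysed acetal hydrolysis, which is easy for a MOM ether ortho to a carbonyl because the freed phenol is hydrogen-bonded to it, and dilute acid at mild temperature should leave the 2,2-dimethylchromene, the aryl methyl ethers and the diketone intact.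

**Compound list**
1 | isovanillin (3-hydroxy-4-methoxybenzaldehyde) | COc1ccc(C=O)cc1O | starting material
2 | 3-(benzyloxy)-4-methoxybenzaldehyde | COc1ccc(C=O)cc1OCc1ccccc1 | intermediate
3 | 3-(benzyloxy)-4-methoxyphenyl formate | COc1ccc(OC=O)cc1OCc1ccccc1 | intermediate
4 | 3-(benzyloxy)-4-methoxyphenol | COc1ccc(O)cc1OCc1ccccc1 | intermediate
5 | 2-(benzyloxy)-1-methoxy-4-(methoxymethoxy)benzene | COCOc1ccc(OC)c(OCc2ccccc2)c1 | intermediate
6 | [2-(benzyloxy)-3-methoxy-6-(methoxymethoxy)phenyl]lithium | [Li]c1c(OCOC)ccc(OC)c1OCc1ccccc1 | intermediate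
7 | lithium [2-(benzyloxy)-3-methoxy-6-(methoxymethoxy)phenyl](dimethylamino)methoxide | [Li]OC(N(C)C)c1c(OCOC)ccc(OC)c1OCc1ccccc1 | intermediate
8 | 2-(benzyloxy)-3-methoxy-6-(methoxymethoxy)benzaldehyde | COCOc1ccc(OC)c(OCc2ccccc2)c1C=O | intermediate
9 | 2-hydroxy-3-methoxy-6-(methoxymethoxy)benzaldehyde | COCOc1ccc(OC)c(O)c1C=O | intermediate
10 | (2-methylprop-1-en-1-yl)boronic acid | CC(C)=CB(O)O | starting material
11 | 2-[1-(dibenzylamino)-3-methylbut-2-en-1-yl]-6-methoxy-3-(methoxymethoxy)phenol (racemic) | COCOc1ccc(OC)c(O)c1C(C=C(C)C)N(Cc1ccccc1)Cc1ccccc1 | intermediate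
12 | (6Z)-2-methoxy-5-(methoxymethoxy)-6-(3-methylbut-2-en-1-ylidene)cyclohexa-2,4-dien-1-one | O=C1C(OC)=CC=C(OCOC)/C1=C/C=C(C)C | intermediate
13 | 8-methoxy-5-(methoxymethoxy)-2,2-dimethyl-2H-chromene | COCOc1ccc(OC)c2c1C=CC(C)(C)O2 | intermediate
14 | 4-methoxyphenylacetic acid | COc1ccc(CC(=O)O)cc1 | starting material
15 | 1-(1H-imidazol-1-yl)-2-(4-methoxyphenyl)ethan-1-one | COc1ccc(CC(=O)n2ccnc2)cc1 | intermediate
16 | N-methoxy-N-methyl-2-(4-methoxyphenyl)acetamide | COc1ccc(CC(=O)N(C)OC)cc1 | intermediate
17 | [8-methoxy-5-(methoxymethoxy)-2,2-dimethyl-2H-chromen-6-yl]lithium | COCOc1c([Li])cc(OC)c2c1C=CC(C)(C)O2 | intermediate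
18 | lithium alkoxide of the tetrahedral adduct of 17 and 16 (racemic) | [Li]OC(Cc1ccc(OC)cc1)(N(C)OC)c1cc(OC)c2c(c1OCOC)C=CC(C)(C)O2 | intermediate
19 | 1-[8-methoxy-5-(methoxymethoxy)-2,2-dimethyl-2H-chromen-6-yl]-2-(4-methoxyphenyl)ethan-1-one | COCOc1c(C(=O)Cc2ccc(OC)cc2)cc(OC)c2c1C=CC(C)(C)O2 | intermediate
20 | 1-[8-methoxy-5-(methoxymethoxy)-2,2-dimethyl-2H-chromen-6-yl]-2-(4-methoxyphenyl)ethane-1,2-dione | COCOc1c(C(=O)C(=O)c2ccc(OC)cc2)cc(OC)c2c1C=CC(C)(C)O2 | intermediate
21 | dielsianone | COc1ccc(C(=O)C(=O)c2cc(OC)c3c(c2O)C=CC(C)(C)O3)cc1 | target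

**Total step count:** 10
**Longest linear sequence:** 9 (steps 1–6 and 8–10, from isovanillin)

**Steps most likely to fail**

1. **Step 6.**
   - Risk: iminium formation at an aldehyde flanked by two ortho oxygens may be slow, so protodeboronation of the alkenylboronic acid could outrun the alkenyl transfer. Expulsion of the amine may also stop short of completion.
   - Fallback: it sets out from 5 and comes back at 13, and it makes steps 4 and 5 unnecessary.
   - Hydrogenolysis of 5 (H2, Pd/C, EtOAc) should give 2-methoxy-5-(methoxymethoxy)phenol F1.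
   - O-alkylation of F1 with 3-chloro-3-methylbut-1-yne (DBU, CuCl2 cat., MeCN, 0 °C) should give 1-methoxy-4-(methoxymethoxy)-2-[(2-methylbut-3-yn-2-yl)oxy]benzene F2.
   - Heating F2 in N,N-diethylaniline or o-xylene brings about an aromatic Claisen rearrangement to the only free ortho carbon. After tautomerisation this gives 6-methoxy-3-(methoxymethoxy)-2-(3-methylbuta-1,2-dien-1-yl)phenol F3.
   - A 1,5-hydrogen shift in F3 leads to the same ortho-quinone methide 12, which closes to 13.

2. **Step 8.**
   - Risk: proton transfer from the acidic benzylic CH2 of the amide to the aryllithium may compete with addition and return unchanged chromene. Incomplete metalation at C6 would have the same effect.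
   - Fallback: it sets out from 13 (through aryllithium 17) and comes back at 19, with the roles of the partners reversed.
   - Aryllithium 17 is quenched with DMF to give 8-methoxy-5-(methoxymethoxy)-2,2-dimethyl-2H-chromene-6-carbaldehyde F4, an electrophile without α-hydrogen.
   - Commercial 4-methoxybenzylmagnesium chloride (THF, 0 °C) adds to F4 to give racemic 1-[8-methoxy-5-(methoxymethoxy)-2,2-dimethyl-2H-chromen-6-yl]-2-(4-methoxyphenyl)ethan-1-ol F5.
   - Dess–Martin periodinane (NaHCO3, CH2Cl2) oxidises the carbinol to 19.

3. **Step 4.**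
   - Risk: removal of a benzylic hydrogen of the OBn group followed by 1,2-Wittig migration may compete with ring lithiation. Metalation at the less crowded position ortho to OMOM alone is also possible.
   - Fallback: it sets out from 1 and comes back at 8, and it fixes the site with a halogen instead of a deprotonation.
   - Bromination of 1 (Br2, NaOAc, Fe cat., AcOH) occurs between CHO and OH and gives 2-bromo-3-hydroxy-4-methoxybenzaldehyde F6.
   - Benzylation (BnBr, K2CO3, DMF) gives 3-(benzyloxy)-2-bromo-4-methoxybenzaldehyde F7.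
   - mCPBA gives 3-(benzyloxy)-2-bromo-4-methoxyphenyl formate F8, and methanolysis (K2CO3 cat., MeOH) gives 3-(benzyloxy)-2-bromo-4-methoxyphenol F9.
   - MOMCl and i-Pr2NEt give 2-(benzyloxy)-3-bromo-1-methoxy-4-(methoxymethoxy)benzene F10.
   - Bromine–lithium exchange (n-BuLi, THF, −78 °C), which is much faster than any deprotonation, produces aryllithium 6, and DMF then delivers 8.

**Further compounds**
F1 | step 6 | 2-methoxy-5-(methoxymethoxy)phenol | COCOc1ccc(OC)c(O)c1
F2 | step 6 | 1-methoxy-4-(methoxymethoxy)-2-[(2-methylbut-3-yn-2-yl)oxy]benzene | COCOc1ccc(OC)c(OC(C)(C)C#C)c1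
F3 | step 6 | 6-methoxy-3-(methoxymethoxy)-2-(3-methylbuta-1,2-dien-1-yl)phenol | COCOc1ccc(OC)c(O)c1C=C=C(C)C
F4 | step 8 | 8-methoxy-5-(methoxymethoxy)-2,2-dimethyl-2H-chromene-6-carbaldehyde | COCOc1c(C=O)cc(OC)c2c1C=CC(C)(C)O2
F5 | step 8 | 1-[8-methoxy-5-(methoxymethoxy)-2,2-dimethyl-2H-chromen-6-yl]-2-(4-methoxyphenyl)ethan-1-ol (racemic) | COCOc1c(C(O)Cc2ccc(OC)cc2)cc(OC)c2c1C=CC(C)(C)O2
F6 | step 4 | 2-bromo-3-hydroxy-4-methoxybenzaldehyde | COc1ccc(C=O)c(Br)c1O
F7 | step 4 | 3-(benzyloxy)-2-bromo-4-methoxybenzaldehyde | COc1ccc(C=O)c(Br)c1OCc1ccccc1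
F8 | step 4 | 3-(benzyloxy)-2-bromo-4-methoxyphenyl formate | COc1ccc(OC=O)c(Br)c1OCc1ccccc1
F9 | step 4 | 3-(benzyloxy)-2-bromo-4-methoxyphenol | COc1ccc(O)c(Br)c1OCc1ccccc1
F10 | step 4 | 2-(benzyloxy)-3-bromo-1-methoxy-4-(methoxymethoxy)benzene | COCOc1ccc(OC)c(OCc2ccccc2)c1Br
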